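**Retrosynthetic overview**
1. Target ⇒ 1,3-O→C benzyl shift ⇒ 4'-O-benzyl ether of the dihydrochalcone. The key disconnection is this benzylic C1–O bond, made by 1,6-oxa-addition of the dihydrochalcone phenol to the lignan p-quinone methide under a chiral Brønsted acid (sets C1).
2. Quinone methide precursor ⇒ benzylic C–O bond formation (DDQ/MeOH C–H methoxylation) on the C2-symmetric bisphenol lignan, whose two benzylic CH2 groups are homotopic.
3. Lignan ⇒ double asymmetric hydrogenation of an E,E-1,4-diaryl-2,3-dimethylbutadiene (sets C2 and C3) ⇒ Cp2Zr-mediated homocoupling of an aryl propyne; then O-demethylation.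
4. Dihydrochalcone ⇒ phloroglucinol + 3-(4-methoxyphenyl)propanoic acid (Friedel–Crafts acylation).
5. Rings: none of the five benzene rings is built. The only rings formed are transient: the zirconacyclopentadiene in step 1 and the cyclohexadienone of the quinone methide in step 6, which re-aromatises.

Assumption: the SMILES is read as 1R,2S,3R on the butyl chain, which corresponds to a (2R,3R)-2,3-dimethyl-1,4-diarylbutane lignan unit; 1-methoxy-4-(prop-1-yn-1-yl)benzene is taken as a catalogue compound.

**Step 1**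
Reactants: 1 1-methoxy-4-(prop-1-yn-1-yl)benzene (2 equiv)
Product: 3 (1E,3E)-1,4-bis(4-methoxyphenyl)-2,3-dimethylbuta-1,3-diene, via zirconacyclopentadiene 2 (not isolated)
Conditions: Cp2ZrCl2 (1 equiv), n-BuLi (2 equiv), THF, −78 °C to rt, 3 h; then 3 M HCl, 0 °C
Reagents that add atoms: none
Why: Negishi reductive alkyne homocoupling (oxidative cyclisation of two alkynes on Cp2Zr, divalent zirconium, generated from Cp2ZrBu2) places the aryl groups α to Zr, and protonolysis of both Zr–C bonds with retention gives the E,E-diene; no stereocentre is formed.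

**Step 2**
Reactants: 3 (1E,3E)-1,4-bis(4-methoxyphenyl)-2,3-dimethylbuta-1,3-diene
Product: 4 1,1'-[(2R,3R)-2,3-dimethylbutane-1,4-diyl]bis(4-methoxybenzene)
Conditions: H2 (50 bar), [Ir(cod)(L)][B(C6H3-3,5-(CF3)2)4] (2 mol %; cod = cycloocta-1,5-diene, L = (S)-4-tert-butyl-2-[2-(di-o-tolylphosphanyl)phenyl]-4,5-dihydrooxazole), CH2Cl2, 25 °C, 16 h
Reagents that add atoms: none
Why: Pfaltz-type asymmetric hydrogenation of unfunctionalised E-trisubstituted aryl alkenes with the cationic [Ir(cod)(L)]+ phosphinooxazoline complex reduces both ArCH=C(CH3) units from the same enantioface under catalyst control, setting C2 and C3 as 2R,3R; the (S)-ligand is expected to give this sense by analogy with (E)-α-methylstilbene giving the (R)-alkane, and the (R)-ligand is used if the first run shows the opposite.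

**Step 3**
Reactants: 4 1,1'-[(2R,3R)-2,3-dimethylbutane-1,4-diyl]bis(4-methoxybenzene)
Product: 5 4,4'-[(2R,3R)-2,3-dimethylbutane-1,4-diyl]diphenol
Conditions: BBr3 (3 equiv), CH2Cl2, −78 °C to rt; then H2O
Reagents that add atoms: none
Why: Lewis acid cleavage of aryl methyl ethers (BBr3 demethylation) leaves the two remote sp3 stereocentres untouched.

**Step 4**
Reactants: 5 4,4'-[(2R,3R)-2,3-dimethylbutane-1,4-diyl]diphenol
Product: 6 4-[(1RS,2S,3R)-4-(4-hydroxyphenyl)-1-methoxy-2,3-dimethylbutyl]phenol
Conditions: DDQ (0.7 equiv), MeOH, 0 °C to rt, 1 h; unreacted 5 recycled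
Reagents that add atoms: methanol, CO
Why: Quinone dehydrogenation: DDQ abstracts hydride from a benzylic C–H para to a phenol OH and the 4-hydroxybenzylic cation is captured at once by the solvent methanol, forming the benzylic C–O bond (benzylic C–H methoxylation); the two benzylic CH2 groups are homotopic so one constitution results, and the C1 epimer mixture is immaterial because C1 is ionised again in step 6.

**Step 5**
Reactants: 7 benzene-1,3,5-triol (phloroglucinol, 1.2 equiv); 8 3-(4-methoxyphenyl)propanoic acid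
Product: 9 1-(2,4,6-trihydroxyphenyl)-3-(4-methoxyphenyl)propan-1-one
Conditions: BF3·OEt2 (neat), 80 °C, 2 h; then aq. NaOAc
Reagents that add atoms: none
Why: BF3-mediated Friedel–Crafts acylation of phloroglucinol by the free acid stops at monoacylation because the acyl group deactivates the ring, and the anisole ether survives.

**Step 6**
Reactants: 6 4-[(1RS,2S,3R)-4-(4-hydroxyphenyl)-1-methoxy-2,3-dimethylbutyl]phenol; 9 1-(2,4,6-trihydroxyphenyl)-3-(4-methoxyphenyl)propan-1-one (2 equiv)
Product: 12 1-{3-[(1R,2S,3R)-1,4-bis(4-hydroxyphenyl)-2,3-dimethylbutyl]-2,4,6-trihydroxyphenyl}-3-(4-methoxyphenyl)propan-1-one, via quinone methide 10 (not isolated), via aryl benzyl ether 11 (not isolated)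
Conditions: 3,3'-bis(2,4,6-triisopropylphenyl)-BINOL N-triflylphosphoramide (10 mol %; whichever enantiomer proves to be the matched one), 5 Å molecular sieves, CH2Cl2/EtOAc 5:1, −20 °C to 0 °C, 24 h
Reagents that add atoms: none
Why: Proposed new method: the chiral acid ionises either epimer of 6 by loss of methanol (taken up by the sieves) to quinone methide 10 and, in the hydrogen-bonded ion pair, the acidic 4'-OH of 9 adds through oxygen to C1 (kinetic 1,6-oxa-addition, as in benzyl aryl ether formation from quinone methides and phenols) on the face anti to the C3 chain in the A(1,3)-minimised conformer (C2–H eclipsing the ring, C2-methyl face open) to give ether 11; the same acid re-ionises that C–O bond and the contact ion pair collapses suprafacially onto the adjacent C3' (1,3-O→C shift, irreversible after tautomerisation to the phenol), so the catalyst pocket reinforces the intrinsic Felkin-type preference and delivers 1R (C3' and C5' are equivalent, so every ortho shift converges on 12); closest known reaction types are chiral phosphoric acid-catalysed 1,6-additions of phenols and naphthols to p-quinone methides generated in situ, and acid-promoted 1,3-O-to-C shifts of benzyl aryl ethers.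

**Compound list**
1 | 1-methoxy-4-(prop-1-yn-1-yl)benzene | CC#Cc1ccc(OC)cc1 | starting material
2 | 1,1-bis(cyclopentadienyl)-2,5-bis(4-methoxyphenyl)-3,4-dimethyl-1-zirconacyclopenta-2,4-diene | COc1ccc(cc1)C2=C(C)C(C)=C(c3ccc(OC)cc3)[Zr]2(C4C=CC=C4)C5C=CC=C5 | intermediate
3 | (1E,3E)-1,4-bis(4-methoxyphenyl)-2,3-dimethylbuta-1,3-diene | COc1ccc(/C=C(C)/C(C)=C/c2ccc(OC)cc2)cc1 | intermediate
4 | 1,1'-[(2R,3R)-2,3-dimethylbutane-1,4-diyl]bis(4-methoxybenzene) | COc1ccc(C[C@@H](C)[C@H](C)Cc2ccc(OC)cc2)cc1 | intermediate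
5 | 4,4'-[(2R,3R)-2,3-dimethylbutane-1,4-diyl]diphenol | Oc1ccc(C[C@@H](C)[C@H](C)Cc2ccc(O)cc2)cc1 | intermediate
6 | 4-[(1RS,2S,3R)-4-(4-hydroxyphenyl)-1-methoxy-2,3-dimethylbutyl]phenol (both C1 epimers) | COC(c1ccc(O)cc1)[C@@H](C)[C@H](C)Cc1ccc(O)cc1 | intermediate
7 | benzene-1,3,5-triol (phloroglucinol) | Oc1cc(O)cc(O)c1 | starting material
8 | 3-(4-methoxyphenyl)propanoic acid | COc1ccc(CCC(=O)O)cc1 | starting material
9 | 1-(2,4,6-trihydroxyphenyl)-3-(4-methoxyphenyl)propan-1-one | COc1ccc(CCC(=O)c2c(O)cc(O)cc2O)cc1 | intermediate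
10 | 4-[(2S,3R)-4-(4-hydroxyphenyl)-2,3-dimethylbutylidene]cyclohexa-2,5-dien-1-one | O=C1C=CC(=C[C@@H](C)[C@H](C)Cc2ccc(O)cc2)C=C1 | intermediate
11 | 1-{4-[(1R,2S,3R)-1,4-bis(4-hydroxyphenyl)-2,3-dimethylbutoxy]-2,6-dihydroxyphenyl}-3-(4-methoxyphenyl)propan-1-one | COc1ccc(CCC(=O)c2c(O)cc(O[C@@H](c3ccc(O)cc3)[C@@H](C)[C@H](C)Cc3ccc(O)cc3)cc2O)cc1 | intermediate
12 | 1-{3-[(1R,2S,3R)-1,4-bis(4-hydroxyphenyl)-2,3-dimethylbutyl]-2,4,6-trihydroxyphenyl}-3-(4-methoxyphenyl)propan-1-one | COc1ccc(CCC(=O)c2c(O)cc(O)c([C@@H](c3ccc(O)cc3)[C@@H](C)[C@H](C)Cc3ccc(O)cc3)c2O)cc1 | target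

**Count**
Total steps: 6. Longest linear sequence: 5 (steps 1, 2, 3, 4, 6).

**Three steps most likely to fail**

Step 6, the proposed new step. The risks are direct, less selective C-attack; tautomerisation of the quinone methide to the 4-alkenylphenol, which would scramble C2; double benzylation of 9; and stalling at ether 11, in which case the mixture is warmed to rt. The fallback uses known chemistry and changes the order of bond formation. It sets out from 6. Compound 6 and phloroglucinol 7 (5 equiv) are stirred with TsOH·H2O (10 mol %) in dioxane at 40 °C, a classical acid-catalysed Friedel–Crafts benzylation through quinone methide 10 under substrate (Felkin) control, which favours the same 1R epimer. It gives 2-[(1R,2S,3R)-1,4-bis(4-hydroxyphenyl)-2,3-dimethylbutyl]benzene-1,3,5-triol F1, purified from its C1 epimer by reverse-phase chromatography. The two free positions of the phloroglucinol ring of F1 are equivalent, so BF3·OEt2-mediated acylation with acid 8 (1.1 equiv, 60–70 °C; any phenyl esters on the lignan rings cleaved with K2CO3/MeOH) comes back to the route at 12.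

Step 2. The risks are incomplete reduction of the hindered conjugated diene, meso content (removed by crystallisation of 5) and the wrong facial sense. The fallback is an auxiliary-controlled oxidative enolate dimerisation and sets out from 8. Acid 8 is activated with pivaloyl chloride/Et3N and coupled with (S)-4-isopropyl-1,3-oxazolidin-2-one (LiCl) to give (4S)-3-[3-(4-methoxyphenyl)propanoyl]-4-(propan-2-yl)-1,3-oxazolidin-2-one F2. Its lithium enolate (LiN(iPr)2, THF, −78 °C) is homocoupled oxidatively with TiCl4 to give (2R,3R)-2,3-bis(4-methoxybenzyl)-1,4-bis[(4S)-2-oxo-4-(propan-2-yl)-1,3-oxazolidin-3-yl]butane-1,4-dione F3. LiBH4 reduction then gives (2R,3R)-2,3-bis(4-methoxybenzyl)butane-1,4-diol F4, MsCl/Et3N gives (2R,3R)-2,3-bis(4-methoxybenzyl)butane-1,4-diyl dimethanesulfonate F5, and LiAlH4 reduction of both mesylates comes back to the route at 4.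

Step 4. The risks are over-oxidation to the aryl ketone, double methoxylation and DDQ–phenol adducts. The fallback replaces hydride abstraction by radical halogenation and sets out from 5. Ac2O/pyridine gives [(2R,3R)-2,3-dimethylbutane-1,4-diyl]di-4,1-phenylene diacetate F6, and Wohl–Ziegler bromination (NBS 0.9 equiv, AIBN, PhCF3, 80 °C) gives 4-[(1RS,2S,3R)-4-(4-acetoxyphenyl)-1-bromo-2,3-dimethylbutyl]phenyl acetate F7. K2CO3 in MeOH at 0 °C then removes both acetates; the phenoxide expels bromide to form quinone methide 10, which adds methanol, coming back to the route at 6.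

**Further compounds**
F1 | step 6 | 2-[(1R,2S,3R)-1,4-bis(4-hydroxyphenyl)-2,3-dimethylbutyl]benzene-1,3,5-triol | Oc1cc(O)c([C@@H](c2ccc(O)cc2)[C@@H](C)[C@H](C)Cc2ccc(O)cc2)c(O)c1
F2 | step 2 | (4S)-3-[3-(4-methoxyphenyl)propanoyl]-4-(propan-2-yl)-1,3-oxazolidin-2-one | COc1ccc(CCC(=O)N2[C@@H](C(C)C)COC2=O)cc1
F3 | step 2 | (2R,3R)-2,3-bis(4-methoxybenzyl)-1,4-bis[(4S)-2-oxo-4-(propan-2-yl)-1,3-oxazolidin-3-yl]butane-1,4-dione | COc1ccc(C[C@@H](C(=O)N2[C@@H](C(C)C)COC2=O)[C@@H](Cc2ccc(OC)cc2)C(=O)N2[C@@H](C(C)C)COC2=O)cc1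
F4 | step 2 | (2R,3R)-2,3-bis(4-methoxybenzyl)butane-1,4-diol | COc1ccc(C[C@@H](CO)[C@H](CO)Cc2ccc(OC)cc2)cc1
F5 | step 2 | (2R,3R)-2,3-bis(4-methoxybenzyl)butane-1,4-diyl dimethanesulfonate | COc1ccc(C[C@@H](COS(C)(=O)=O)[C@H](COS(C)(=O)=O)Cc2ccc(OC)cc2)cc1
F6 | step 4 | [(2R,3R)-2,3-dimethylbutane-1,4-diyl]di-4,1-phenylene diacetate | CC(=O)Oc1ccc(C[C@@H](C)[C@H](C)Cc2ccc(OC(C)=O)cc2)cc1
F7 | step 4 | 4-[(1RS,2S,3R)-4-(4-acetoxyphenyl)-1-bromo-2,3-dimethylbutyl]phenyl acetate | CC(=O)Oc1ccc(C(Br)[C@@H](C)[C@H](C)Cc2ccc(OC(C)=O)cc2)cc1
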